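**Strategy.** The target is cut at the two benzylic bonds C1′–C2′ and C13′–C14′ of its tetradecane tether (ring atoms: C1 carbonyl, C2 chain-bearing, C3 hydroxyl, C4 carbonyl, C5 methyl, C6 methoxy). Because C1′ sits on C2, directly beside oxygenated C1, it can be unmasked as the exocyclic CH2 of an ortho-quinone methide (C1=O, C2=C1′H2). One operation lets both ends of a C12 bis-Grignard reagent add to two such methides, assembling the whole carbon framework and regenerating both arenes. The methide precursor is a fully substituted ortho-(Boc-oxy)benzyl alcohol whose C3/C4 oxygens are tied up as an acetonide and whose C6 oxygen is already the methyl ether.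

Key step: step 8

Step 1
Reactants: 1 3-methoxy-2-methylphenol
Product: 2 2-methoxy-3-methyl-1,4-benzoquinone
Conditions: (KO3S)2NO (2.2 equiv), KH2PO4, H2O/acetone, 0 °C to rt
Reagents that add atoms: potassium nitrosodisulfonate (KO3S)2NO, [K+].[K+].[O]N(S(=O)(=O)[O-])S(=O)(=O)[O-]
Why: Teuber oxidation, in which the nitroxyl radical removes the phenolic hydrogen and a second equivalent couples at the unsubstituted carbon para to the hydroxyl, so that loss of (KO3S)2NH should give the para-quinone.

Step 2
Reactants: 2 2-methoxy-3-methyl-1,4-benzoquinone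
Product: 3 5-methoxy-6-methylbenzene-1,2,4-triyl triacetate
Conditions: Ac2O, H2SO4 (cat.), 0 °C to rt; ice water
Reagents that add atoms: acetic anhydride, CC(=O)OC(C)=O
Why: Thiele–Winter acetoxylation, in which the methoxy group on C2 of the quinone deactivates the C4 carbonyl as a vinylogous ester, so acetate should add in a conjugate sense through the C1 carbonyl at C5 (para to the methoxy group) before enolisation and peracetylation.

Step 3
Reactants: 3 5-methoxy-6-methylbenzene-1,2,4-triyl triacetate
Product: 5 6-methoxy-2,2,7-trimethyl-1,3-benzodioxol-5-ol, via 5-methoxy-6-methylbenzene-1,2,4-triol 4 (not isolated)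
Conditions: HCl (from AcCl), MeOH, Ar, 50 °C; evaporate; then Me2C(OMe)2, TsOH·H2O (cat.), toluene, 90 °C, 4 Å molecular sieves, Ar
Reagents that add atoms: 2,2-dimethoxypropane, COC(C)(C)OC
Why: Acid-catalysed transesterification followed by acetal exchange (isopropylidene ketal formation), in which only the adjacent pair of hydroxyls can close the five-membered dioxole, so the lone hydroxyl beside the methoxy group stays free and the oxidation-prone triol never meets air.

Step 4
Reactants: 5 6-methoxy-2,2,7-trimethyl-1,3-benzodioxol-5-ol
Product: 6 5-hydroxy-6-methoxy-2,2,7-trimethyl-1,3-benzodioxole-4-carbaldehyde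
Conditions: MgCl2 (anhydrous), Et3N, (CH2O)n, THF, reflux
Reagents that add atoms: formaldehyde (as paraformaldehyde), C=O
Why: Magnesium-mediated ortho-formylation (Casnati–Skattebøl reaction), in which the magnesium phenoxide delivers formaldehyde to the only unsubstituted ring carbon, which is ortho to the hydroxyl, and a second formaldehyde oxidises the benzylic alkoxide to the aldehyde by hydride transfer.

Step 5
Reactants: 6 5-hydroxy-6-methoxy-2,2,7-trimethyl-1,3-benzodioxole-4-carbaldehyde
Product: 7 tert-butyl 4-formyl-6-methoxy-2,2,7-trimethyl-1,3-benzodioxol-5-yl carbonate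
Conditions: Boc2O, i-Pr2NEt, DMAP (cat.), CH2Cl2, 0 °C to rt
Reagents that add atoms: di-tert-butyl dicarbonate, CC(C)(C)OC(=O)OC(=O)OC(C)(C)C
Why: DMAP-catalysed O-acylation of a phenol to its tert-butyl carbonate, which should succeed on the hydrogen-bonded, doubly ortho-substituted phenol because the acylpyridinium species is a strong acyl donor and no other nucleophilic group is present.

Step 6
Reactants: 7 tert-butyl 4-formyl-6-methoxy-2,2,7-trimethyl-1,3-benzodioxol-5-yl carbonate
Product: 8 tert-butyl 4-(hydroxymethyl)-6-methoxy-2,2,7-trimethyl-1,3-benzodioxol-5-yl carbonate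
Conditions: BH3·THF, THF, 0 °C; MeOH, then pH 7 phosphate buffer
Reagents that add atoms: none
Why: Chemoselective aldehyde reduction with borane, chosen because the neutral alkoxyborane is too weakly nucleophilic to attack the neighbouring aryl carbonate, whereas the metal alkoxide from a borohydride would trigger carbonate transfer, methide formation and over-reduction to the methylarene.

Step 7
Reactants: 9 1,12-dibromododecane
Product: 10 dodecane-1,12-diylbis(magnesium bromide)
Conditions: Mg turnings, I2 (cat.), THF, 50 °C, slow addition of 9; titrate before use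
Reagents that add atoms: magnesium, [Mg]
Why: Grignard reagent formation by insertion of magnesium into both primary C–Br bonds, where the twelve-carbon spacer disfavours cyclisation and slow addition limits intermolecular Wurtz coupling.

Step 8
Reactants: 8 tert-butyl 4-(hydroxymethyl)-6-methoxy-2,2,7-trimethyl-1,3-benzodioxol-5-yl carbonate (two equivalents), 10 dodecane-1,12-diylbis(magnesium bromide)
Product: 13 1,14-bis(5-hydroxy-6-methoxy-2,2,7-trimethyl-1,3-benzodioxol-4-yl)tetradecane, via benzylic carbonate phenoxide 11 (not isolated), via ortho-quinone methide 12 (not isolated)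
Conditions: 8 (2.1 equiv), t-BuMgCl (2.1 equiv), THF, −78 °C; then 10 (1.0 equiv), −78 °C to rt; aq. NH4Cl
Reagents that add atoms: none
Why: t-BuMgCl deprotonates the benzylic hydroxyl of 8 without adding to it; on warming, the chloromagnesium alkoxide attacks the adjacent aryl carbonate through a six-membered transition state, the Boc group moves to the benzylic oxygen (11), and the freed phenoxide expels tert-butyl carbonate in a 1,4-elimination to give methide 12. Each C–Mg terminus of 10 then adds in a 1,4-sense to the exocyclic methylene, which restores the arene as a magnesium phenoxide and forms the C1′–C2′ and C13′–C14′ bonds. The closest known reaction type is the base-triggered generation of ortho-quinone methides from ortho-(tert-butoxycarbonyloxy)benzyl alcohols with in situ conjugate addition of alkyl Grignard reagents. No ring is closed and no stereocentre is created. The step needs conjugate addition to outrun self-condensation of 12 and needs both termini of 10 to react: the first is secured by releasing 12 gradually below 0 °C with the Grignard reagent already present and by the fully substituted ring, which leaves the methylene (stabilised by the C3 oxygen and C5 methyl) as the only open electrophilic site, and the second by a slight excess of 8 over the C–Mg bonds.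

Step 9
Reactants: 13 1,14-bis(5-hydroxy-6-methoxy-2,2,7-trimethyl-1,3-benzodioxol-4-yl)tetradecane
Product: 15 3,3'-(tetradecane-1,14-diyl)bis(2-hydroxy-5-methoxy-6-methylcyclohexa-2,5-diene-1,4-dione), via bis(benzenetriol) 14 (not isolated)
Conditions: CF3CO2H/H2O (9:1 v/v), CH2Cl2, Ar, rt; evaporate; then O2 (1 atm), EtOAc/aq. phosphate buffer (pH 7), rt
Reagents that add atoms: none
Why: Acid-catalysed hydrolysis of both aryl isopropylidene ketals followed by autoxidation of a hydroxyhydroquinone, in which the para-related C1 and C4 hydroxyls of each ring become the quinone carbonyls while the C3 hydroxyl and the C6 methyl ether remain, so the methoxy position is fixed by the ether carried from compound 1.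

**Compound list**

1 | 3-methoxy-2-methylphenol | COc1cccc(O)c1C | starting material
2 | 2-methoxy-3-methyl-1,4-benzoquinone | COC1=C(C)C(=O)C=CC1=O | intermediate
3 | 5-methoxy-6-methylbenzene-1,2,4-triyl triacetate | COc1c(C)c(OC(C)=O)c(OC(C)=O)cc1OC(C)=O | intermediate
4 | 5-methoxy-6-methylbenzene-1,2,4-triol (formed in the flask, not isolated) | COc1c(C)c(O)c(O)cc1O | intermediate
5 | 6-methoxy-2,2,7-trimethyl-1,3-benzodioxol-5-ol | COc1c(C)c2OC(C)(C)Oc2cc1O | intermediate
6 | 5-hydroxy-6-methoxy-2,2,7-trimethyl-1,3-benzodioxole-4-carbaldehyde | COc1c(C)c2OC(C)(C)Oc2c(C=O)c1O | intermediate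
7 | tert-butyl 4-formyl-6-methoxy-2,2,7-trimethyl-1,3-benzodioxol-5-yl carbonate | COc1c(C)c2OC(C)(C)Oc2c(C=O)c1OC(=O)OC(C)(C)C | intermediate
8 | tert-butyl 4-(hydroxymethyl)-6-methoxy-2,2,7-trimethyl-1,3-benzodioxol-5-yl carbonate | COc1c(C)c2OC(C)(C)Oc2c(CO)c1OC(=O)OC(C)(C)C | intermediate
9 | 1,12-dibromododecane | BrCCCCCCCCCCCCBr | starting material
10 | dodecane-1,12-diylbis(magnesium bromide) | Br[Mg]CCCCCCCCCCCC[Mg]Br | intermediate
11 | chloromagnesium 4-{[(tert-butoxycarbonyl)oxy]methyl}-6-methoxy-2,2,7-trimethyl-1,3-benzodioxol-5-olate (formed in the flask, not isolated) | COc1c(C)c2OC(C)(C)Oc2c(COC(=O)OC(C)(C)C)c1O[Mg]Cl | intermediate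
12 | 6-methoxy-2,2,7-trimethyl-4-methylidene-1,3-benzodioxol-5(4H)-one (ortho-quinone methide, not isolated) | COC1=C(C)C2=C(OC(C)(C)O2)C(=C)C1=O | intermediate
13 | 1,14-bis(5-hydroxy-6-methoxy-2,2,7-trimethyl-1,3-benzodioxol-4-yl)tetradecane | COc1c(C)c2OC(C)(C)Oc2c(CCCCCCCCCCCCCCc3c(O)c(OC)c(C)c4OC(C)(C)Oc34)c1O | intermediate
14 | 3,3'-(tetradecane-1,14-diyl)bis(5-methoxy-6-methylbenzene-1,2,4-triol) (formed in the flask, not isolated) | COc1c(C)c(O)c(O)c(CCCCCCCCCCCCCCc2c(O)c(OC)c(C)c(O)c2O)c1O | intermediate
15 | 3,3'-(tetradecane-1,14-diyl)bis(2-hydroxy-5-methoxy-6-methylcyclohexa-2,5-diene-1,4-dione) | COC1=C(C)C(=O)C(O)=C(CCCCCCCCCCCCCCC2=C(O)C(=O)C(C)=C(OC)C2=O)C1=O | target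

**Totals.** Total step count: 9. Longest linear sequence: 8 steps (steps 1–6, 8 and 9); step 7 is a one-step branch.

**Steps most likely to fail**

Step 8. The methide may condense with itself faster than it is intercepted, or only one C–Mg terminus of the tether may react, leaving one-sided adducts. The fallback builds the tether by olefination and reduction instead; it sets out from 6 and 9 and comes back at 13. Heating 9 with PPh3 in MeCN should give dodecane-1,12-diylbis(triphenylphosphonium) dibromide F1. Its bis-ylide (KN(SiMe3)2, THF) would be combined with the potassium phenoxide of 6 in a double Wittig reaction to give 4,4'-[(1Z,13Z)-tetradeca-1,13-diene-1,14-diyl]bis(6-methoxy-2,2,7-trimethyl-1,3-benzodioxol-5-ol) F2, whose alkene geometry is of no consequence. Hydrogenation (H2, Pd/C, EtOAc) then returns to the route at 13.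

Step 2. Acetate addition may lose its regioselectivity if the methoxy group, flanked by a carbonyl and a methyl group, twists out of conjugation and directs less strongly. The fallback fixes every oxygen position by substitution chemistry; it sets out from 1 and comes back at 5. Casnati–Skattebøl formylation (MgCl2, Et3N, (CH2O)n) at the only free ortho position should give 2-hydroxy-4-methoxy-3-methylbenzaldehyde F3. Dakin oxidation (H2O2, NaOH) gives 4-methoxy-3-methylbenzene-1,2-diol F4, and ketalisation (Me2C(OMe)2, TsOH·H2O) gives 5-methoxy-2,2,4-trimethyl-1,3-benzodioxole F5. Vilsmeier–Haack formylation (POCl3, DMF), directed by the ortho methoxy group and the para dioxole oxygen, gives 6-methoxy-2,2,7-trimethyl-1,3-benzodioxole-5-carbaldehyde F6. Baeyer–Villiger oxidation (mCPBA) gives 6-methoxy-2,2,7-trimethyl-1,3-benzodioxol-5-yl formate F7, and methanolysis (K2CO3, MeOH) returns to the route at 5.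

Step 6. The Boc group may transfer to the benzylic oxygen during reduction or work-up, with elimination and over-reduction of the benzylic position. The fallback reverses the order of reduction and carbonate formation; it sets out from 6 and comes back at 8. NaBH4 reduction of the free hydroxy aldehyde (MeOH/THF, 0 °C) should give 4-(hydroxymethyl)-6-methoxy-2,2,7-trimethyl-1,3-benzodioxol-5-ol F8. Phenoxide-selective carbonate formation under phase transfer (Boc2O, aq. NaOH, (Bu4N)HSO4, CH2Cl2, 0 °C) then returns to the route at 8.

**Further compounds**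

F1 | step 8 | dodecane-1,12-diylbis(triphenylphosphonium) dibromide | [Br-].[Br-].c1ccccc1[P+](c1ccccc1)(c1ccccc1)CCCCCCCCCCCC[P+](c1ccccc1)(c1ccccc1)c1ccccc1
F2 | step 8 | 4,4'-[(1Z,13Z)-tetradeca-1,13-diene-1,14-diyl]bis(6-methoxy-2,2,7-trimethyl-1,3-benzodioxol-5-ol) | COc1c(C)c2OC(C)(C)Oc2c(/C=C\CCCCCCCCCC/C=C\c3c(O)c(OC)c(C)c4OC(C)(C)Oc34)c1O
F3 | step 2 | 2-hydroxy-4-methoxy-3-methylbenzaldehyde | COc1ccc(C=O)c(O)c1C
F4 | step 2 | 4-methoxy-3-methylbenzene-1,2-diol | COc1ccc(O)c(O)c1C
F5 | step 2 | 5-methoxy-2,2,4-trimethyl-1,3-benzodioxole | COc1ccc2OC(C)(C)Oc2c1C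
F6 | step 2 | 6-methoxy-2,2,7-trimethyl-1,3-benzodioxole-5-carbaldehyde | COc1c(C)c2OC(C)(C)Oc2cc1C=O
F7 | step 2 | 6-methoxy-2,2,7-trimethyl-1,3-benzodioxol-5-yl formate | COc1c(C)c2OC(C)(C)Oc2cc1OC=O
F8 | step 6 | 4-(hydroxymethyl)-6-methoxy-2,2,7-trimethyl-1,3-benzodioxol-5-ol | COc1c(C)c2OC(C)(C)Oc2c(CO)c1O
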